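**Retrosynthetic overview**
1. Forward order of compounds: 1 (3,6-dibromo-2-fluorobenzaldehyde) → 2 → 3 → 4 → 5 → 6 (target). Ring A (the dibrominated benzene ring) is bought intact; ring B (the pyrrole ring) is closed last.
2. 6 ⇒ 5 ⇒ 4: the N1–C2 bond and the C3–Cl bond are cut together (anti-chloroamination of a 1-bromoalkyne made in the flask from a gem-dibromoalkene; the C2–Br is already in place).
3. 4 ⇒ 3: the exocyclic C=C bond, by dibromomethylenation of the aldehyde.
4. 3 ⇒ 1: the aryl C–N bond, by SNAr of fluoride with azide, then reduction.

Assumption: the target has no stereocentre and no stereogenic double bond, so it is achiral and is made as drawn; 1 is taken as a catalogue compound.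

**Step 1**
Reactants: 1 3,6-dibromo-2-fluorobenzaldehyde
Product: 3 2-amino-3,6-dibromobenzaldehyde, via aryl azide 2 (not isolated)
Conditions: NaN3 (1.1 equiv), DMSO, 50 °C; then Fe powder, NH4Cl, EtOH/H2O, 60 °C
Reagents that add atoms: sodium azide, [Na+].[N-]=[N+]=[N-]
Why: SNAr of azide at the C–F carbon, which is activated by the ortho formyl group and the ortho bromine (fluoride leaves far faster than the bromide that is also ortho to the aldehyde), followed by a Béchamp-type iron reduction of the aryl azide that leaves the aldehyde and the aryl bromides untouched; no stereocentre is formed.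

**Step 2**
Reactants: 3 2-amino-3,6-dibromobenzaldehyde
Product: 4 3,6-dibromo-2-(2,2-dibromovinyl)aniline
Conditions: CBr4 (2 equiv), PPh3 (2 equiv), Zn dust (2 equiv), CH2Cl2, rt, 24 h; then 3, rt
Reagents that add atoms: carbon tetrabromide, BrC(Br)(Br)Br
Why: Ramirez dibromomethylenation (first stage of the Corey–Fuchs sequence), a Wittig reaction of the aldehyde with Ph3P=CBr2, in which zinc removes Ph3PBr2 so that the hindered, electron-poor free NH2 is not phosphorylated; no stereocentre is formed.

**Step 3**
Reactants: 4 3,6-dibromo-2-(2,2-dibromovinyl)aniline
Product: 6 2,4,7-tribromo-3-chloro-1H-indole, via bromoalkyne 5 (not isolated)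
Conditions: Cs2CO3 (2.5 equiv), C2Cl6 (1.2 equiv), DMSO, 25 to 70 °C, N2, dark
Reagents that add atoms: hexachloroethane, ClC(Cl)(Cl)C(Cl)(Cl)Cl
Why: Proposed new method: a base-triggered dehydrobrominative anti-chloroamination, in which Cs2CO3 effects E2 loss of HBr from the gem-dibromoalkene to give 1-bromoalkyne 5, the ortho nitrogen (acidified by the ring bromines, reacting as its cesium anilide) adds 5-endo-dig to the bromine-bearing alkyne carbon (the only ring size the tether allows), and the resulting C3 carbanion (or the 2-bromoindolide it relaxes to) abstracts Cl+ from C2Cl6 in a halophilic substitution that expels tetrachloroethylene and chloride; the N1–C2 bond, ring B and the C3–Cl bond thus form in one operation, and because C2Cl6 does not chlorinate neutral arenes the free para position of the aniline is spared; the closest known reaction types are the base-mediated cyclisation of ortho-(gem-dibromovinyl)sulfonanilides to 2-bromoindoles and the chlorination of carbanions by C2Cl6, whose union on a free-NH2 haloalkyne is unreported; no stereocentre is formed.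

**Compound list**
1 | 3,6-dibromo-2-fluorobenzaldehyde | O=Cc1c(F)c(Br)ccc1Br | starting material
2 | 2-azido-3,6-dibromobenzaldehyde (aryl azide) | [N-]=[N+]=Nc1c(Br)ccc(Br)c1C=O | intermediate
3 | 2-amino-3,6-dibromobenzaldehyde | Nc1c(Br)ccc(Br)c1C=O | intermediate
4 | 3,6-dibromo-2-(2,2-dibromovinyl)aniline | Nc1c(Br)ccc(Br)c1C=C(Br)Br | intermediate
5 | 3,6-dibromo-2-(bromoethynyl)aniline (bromoalkyne) | Nc1c(Br)ccc(Br)c1C#CBr | intermediate
6 | 2,4,7-tribromo-3-chloro-1H-indole | Clc1c(Br)[nH]c2c(Br)ccc(Br)c12 | target

**Step count and risks**
Total steps: 3. Longest linear sequence: 3.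

Steps most likely to fail:

Step 3 (the proposed new step). Risks are Br+ transfer from 5 to the C3 carbanion (giving the 2,3-dibromo analogue), over-chlorination of the product anion to a 3,3-dichloroindolenine, and N-chlorination of the anilide. The fallback uses known chemistry and sets out from 4. Intramolecular palladium-catalysed C–N coupling of the vinylic C–Br with the free NH2 (Pd2(dba)3 as the zerovalent palladium source, P(t-Bu)3, K3PO4, toluene, 100 °C) gives 2,4,7-tribromo-1H-indole F3. The bulky phosphine makes oxidative addition into the remaining C–Br bonds reversible. Electrophilic chlorination of F3 at C3 with NCS (1.0 equiv) in DMF at 0 °C then gives the target, so the fallback comes back to the route at 6.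

Step 2. The aldehyde is flanked by NH2 and Br and is a vinylogous amide, so it may react slowly with the bulky ylide, and the NH2 may be attacked by bromophosphonium species. The fallback sets out from 3. Ohira–Bestmann homologation (dimethyl (1-diazo-2-oxopropyl)phosphonate, K2CO3, MeOH, rt), which uses a small phosphonate carbanion and no phosphine, gives 3,6-dibromo-2-ethynylaniline F2. Halophilic C–H bromination of the alkyne (CBr4, KOH, catalytic 18-crown-6, toluene, rt), which cannot brominate the aniline ring, then gives bromoalkyne 5. The fallback comes back to the route at 5, which is isolated and put through step 3 with one equivalent less Cs2CO3.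

Step 1. The azide SNAr may be slow, the ortho-azido aldehyde may close to an anthranil on heating, or the aldehyde may suffer during reduction. The fallback sets out from 1. Treatment with 2,4-dimethoxybenzylamine (2.5 equiv, K2CO3, DMSO, 80 °C) first forms the aldimine, which activates the ortho fluoride for SNAr by a second amine, giving 3,6-dibromo-N-(2,4-dimethoxybenzyl)-2-[(E)-(2,4-dimethoxybenzylimino)methyl]aniline F1. Aqueous TFA in CH2Cl2 (rt to 40 °C) hydrolyses the imine and cleaves the N-benzyl group, so the fallback comes back to the route at 3.

**Further compounds**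
F1 | step 1 | 3,6-dibromo-N-(2,4-dimethoxybenzyl)-2-[(E)-(2,4-dimethoxybenzylimino)methyl]aniline | COc1ccc(CNc2c(Br)ccc(Br)c2/C=N/Cc2ccc(OC)cc2OC)c(OC)c1
F2 | step 2 | 3,6-dibromo-2-ethynylaniline | Nc1c(Br)ccc(Br)c1C#C
F3 | step 3 | 2,4,7-tribromo-1H-indole | Brc1cc2c(Br)ccc(Br)c2[nH]1
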